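## Structural features

The target 8 is 3,5-dibromo-2-(5-bromo-2-methoxyphenoxy)phenol: two benzene rings joined only through one diaryl ether oxygen, with no further ring and no stereocentre, so there is no stereochemical relationship to control. Ring A is an anisole with OMe on C1, bromine para to it on C4 and the ether oxygen on C6, ortho to the methoxy group. Ring B carries the ether oxygen on C1, a free hydroxyl on C2 and bromines on C4 and C6; it is the oxygen of a 2,4-dibromophenol with a second oxygen on the one remaining ortho carbon. The ether oxygen is therefore flanked by three ortho substituents (OMe on ring A, OH and Br on ring B), and the oxygen of ring B is a weak, hindered nucleophile. The fragile points are the three aryl C–Br bonds, which exclude hydrogenolysis, unselective halogen–metal exchange and hot transition-metal couplings, and the electron-rich catechol-type phenol, which is oxidant-sensitive once free. The real difficulty is to form this hindered ether with every halogen on a defined carbon and with the two oxygens of each ring differentiated, which argues against late electrophilic bromination. The key step uses the O–C1–C2–heteroatom array of ring B: an iodonium centre on C2 brings C6 of ring A within reach of the phenolate oxygen through the five-atom array O–C1–C2–I–C6, so ring A can shift from iodine to oxygen and leave iodine on C2 as the placeholder for the hydroxyl.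

## Logic of the disconnections

From 8 to 5: the C2–OH bond of ring B is cut and replaced by a C2–I bond. The hydroxyl is then the footprint of the iodine that the ether-forming step leaves behind, so no phenol protecting group is needed and the oxidant-sensitive free phenol appears only at the end. The forward step must convert one C–I bond into C–O beside three C–Br bonds; this is asked of a low-temperature iodine–magnesium exchange, passing through 6 and 7 in one flask.

From 5 to 4: the ether bond between the oxygen of ring B and C6 of ring A is cut, and C6 is reconnected to the iodine on C2 of ring B. The hindered intermolecular aryl ether synthesis becomes an isomerisation of a zwitterion, with no atom gained or lost and no metal near the bromides. The forward step requires the phenolate oxygen to attack the ipso carbon on iodine faster than 4 fragments.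

From 4 to 2 and 3: the bond between iodine and the ring B carbon (C2 of ring B in 8, the free ortho carbon of 3) is cut. This splits the molecule into two monocyclic pieces, each with all its halogens and its oxygen already in place. The forward step requires the electrophilic iodine of 2 to go to that ortho carbon of 3 instead of oxidising the phenol; 3 has bromine on its other ortho carbon and on its para carbon, so no other site is open.

From 2 to 1: the two iodine–acetate bonds are cut, leading back to 1, which carries the complete substitution pattern of ring A. The forward step is an oxidation at iodine that must leave the electron-rich anisole ring alone.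

## Other disconnections considered

Alternative 1: The cut goes through ring A at C5–C6 and C2–C3, so ring A is assembled from a three-carbon ketone and a three-carbon iminium unit.
- Forward plan: 2-(benzyloxy)-4,6-dibromophenol A1 would be O-alkylated with an α-halo ketone to 1-[2-(benzyloxy)-4,6-dibromophenoxy]propan-2-one A2. The ketone A2 would condense twice with 2-bromo-1,3-bis(dimethylamino)trimethinium hexafluorophosphate A3 under KOt-Bu, with loss of two amine molecules, closing ring A as 2-[2-(benzyloxy)-4,6-dibromophenoxy]-4-bromophenol A4. O-Methylation of A4 would give 1-(benzyloxy)-3,5-dibromo-2-(5-bromo-2-methoxyphenoxy)benzene A5, and debenzylation of A5 would give 8.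
- In favour: the hindered oxygen of ring B is joined to an sp3 carbon by simple substitution and never has to be arylated. The bromine of ring A arrives with A3 on a fixed carbon, so the substitution pattern of A4 follows from constitution, which makes this plan the equal of the chosen one in regiochemical certainty. The second oxygen of ring B is present from the start, so no carbon–halogen bond has to become C–OH beside three bromides; on that point this plan is the better one.
- Against: phenol-forming [3+3] condensations of vinamidinium salts are at their best with ketones flanked by two activated methylene groups. A2 offers one unactivated methyl group and one methylene carrying a bulky aryloxy group on a ring-forming carbon. The strongly basic medium may also attack the C–Br bond of A3 or cause self-condensation of A2 before A4 can form.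
- Comparison: structurally it needs a benzyl group whose removal must spare three C–Br bonds and the methyl ether, so hydrogenolysis is excluded. Mechanistically it replaces one unimolecular isomerisation by a double condensation with several branching points. In step count it needs four steps from A1, five from purchasable material with A3 not counted, against four in the chosen plan.

Alternative 2: Ring B is cut at C1–C6 and C2–C3 into a four-carbon diene and a two-carbon alkyne.
- Forward plan: 3,5-dibromo-2H-pyran-2-one A6 and 2-[(2-methoxyphenoxy)ethynyl]-4,4,5,5-tetramethyl-1,3,2-dioxaborolane A7 would combine by [4+2] cycloaddition and decarboxylative aromatisation to 2-[3,5-dibromo-2-(2-methoxyphenoxy)phenyl]-4,4,5,5-tetramethyl-1,3,2-dioxaborolane A8. Bromination of ring A of A8 para to the methoxy group would give 2-[3,5-dibromo-2-(5-bromo-2-methoxyphenoxy)phenyl]-4,4,5,5-tetramethyl-1,3,2-dioxaborolane A9, and oxidation of the C–B bond of A9 would give 8.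
- In favour: the fully substituted ring B of A8 is created with the ether oxygen already attached, so no hindered aryl–oxygen bond has to be made. Boron becomes hydroxyl by a plain peroxide oxidation without any organometallic reagent, which is milder than the last step of the chosen plan and is the better solution on that point. Counted from A6 and A7 it is three steps, one fewer than the chosen plan.
- Against: A7 is an electron-rich, sensitive ynol ether boronate that would itself need several steps, so the real step count is higher. The cycloaddition needs high temperature. Its regiochemistry rests on the aryloxy carbon of A7 bonding to the bromine-bearing C3 of A6 while the boryl group exerts its own directing effect, so the constitution of A8 rests on a preference and not on connectivity as in the chosen plan. The bromine of ring A must be introduced late, with the risk of substitution para to the aryloxy oxygen and of ipso-bromodeboronation, and it must precede the oxidation because the free phenol ring would otherwise be the most reactive one.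
- Comparison: mechanistically both plans rely on a pericyclic or ligand-coupling event without a catalyst. The chosen plan carries all three bromines from purchased materials, whereas this one leaves one of them to a selectivity question.

Alternative 3: The cut is the C1–OMe bond of ring A together with the aromaticity of that ring, which is carried as a cyclohexenone.
- Forward plan: 2-[2-(benzyloxy)-4,6-dibromophenoxy]cyclohex-2-en-1-one A10 would be made from the phenol A1 of alternative 1 by opening of an α,β-epoxy ketone and loss of water. Heating A10 with I2 in MeOH would give 1-(benzyloxy)-3,5-dibromo-2-(2-methoxyphenoxy)benzene A11 through enol ether formation, iodination–elimination and aromatisation. Bromination of ring A of A11 would lead to the benzyl ether A5 of alternative 1, and debenzylation of A5 would give 8.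
- In favour: the ether bond is made by attack of the phenoxide on an sp3 carbon, which tolerates the two ortho substituents and uses no transition metal beside the bromides; here the plan is the equal of the chosen one. The methyl ether of A11 is created in the aromatisation itself, so no separate methylation is needed, and the reagents are inexpensive.
- Against: ring A of A11 arrives without its bromine, so a late electrophilic bromination must choose the position para to OMe over the one para to the aryloxy oxygen, whereas the chosen plan buys that bromine in place. Iodine in hot methanol generates acid and may also iodinate the newly formed electron-rich anisole ring. A benzyl group has to be removed without hydrogenolysis.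
- Comparison: mechanistically it is a multi-event oxidation against a single intramolecular aryl shift. In step count it needs four steps from A1, five from purchasable material, against four.

Key step: step 3

Remark on the chemistry: 8 is achiral, so no stereodescriptor is needed; 4 is used as the free zwitterion without a protecting group, and 1 is oxidised with NaBO3·4H2O in AcOH in place of a peracid because its anisole ring is electron-rich.

## Route

Step 1
Reactants: 1 4-bromo-2-iodoanisole (4-bromo-2-iodo-1-methoxybenzene)
Product: 2 4-bromo-2-(diacetoxyiodo)anisole (the 5-bromo-2-methoxyphenyl group on trivalent iodine that carries two acetate ligands)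
Conditions: NaBO3·4H2O (10 equiv), AcOH, 40–45 °C; H2O, extraction, trituration
Reagents that add atoms: acetic acid, CC(=O)O
Why: Oxidation of an aryl iodide to the (diacetoxyiodo)arene with NaBO3·4H2O in AcOH is a standard, mild method that tolerates alkoxy and halogen substituents; the ortho methoxy oxygen stabilises the trivalent iodine by a secondary I···O contact and the ring bromine is inert.

Step 2
Reactants: 2 4-bromo-2-(diacetoxyiodo)anisole; 3 2,4-dibromophenol
Product: 4 2,4-dibromo-6-[(5-bromo-2-methoxyphenyl)iodonio]phenolate (zwitterion)
Conditions: KOH (2.1 equiv), MeOH, −10 → 0 °C, dark; filtration of the precipitate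
Reagents that add atoms: none
Why: This is the known preparation of aryliodonium phenolates from acidic phenols and (diacetoxyiodo)arenes in methanolic KOH: the phenoxide of 3 exchanges a ligand at the trivalent iodine of 2, iodine is delivered to the only unsubstituted ortho carbon (C6 of 3, the other ortho and the para carbon carrying bromine), and loss of the ring proton gives the neutral zwitterion, which should precipitate from cold methanol. The two bromines make the phenoxide a poor substrate for oxidative dearomatisation and acidic enough to stay as the phenolate.

Step 3
Reactants: 4 2,4-dibromo-6-[(5-bromo-2-methoxyphenyl)iodonio]phenolate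
Product: 5 1,5-dibromo-2-(5-bromo-2-methoxyphenoxy)-3-iodobenzene
Conditions: MeCN (0.05 M), reflux, N2, dark; DMF, 100 °C if slow
Reagents that add atoms: none
Why: On heating, the phenolate oxygen of ring B in 4 attacks the ipso carbon of the anisyl group on iodine (C6 of ring A) through a five-membered spiro, Meisenheimer-like transition state made of O, C1 and C2 of ring B, iodine and C6; the C6–I bond breaks as the C6–O bond forms, and trivalent iodine is reduced to monovalent iodine that stays on ring B as the aryl iodide of 5. The closest known reaction type is the heat-induced iodine-to-oxygen 1,4 aryl shift by which 2-(aryliodonio)phenolates isomerise to aryl 2-iodophenyl ethers, an intramolecular Smiles-type ligand coupling documented for nitro-substituted phenolates, of which the dibromophenolate is a further member. No ring is closed in the product, the five-membered array existing only in the transition state, and no stereocentre is formed. Which aryl group moves and where iodine ends follow from the constitution of 4, because the second carbon ligand of iodine is ring B itself. The selectivity that is needed is aryl shift over fragmentation of 4 with loss of aryl iodide 1 (carbene- or radical-type decomposition) and over intermolecular aryl transfer. The substrate helps in three ways: the aryliodonio group is an exceptionally good leaving group and makes C6 of ring A electrophilic without a nitro group, the bromine meta and the methoxy oxygen ortho to C6 add inductive activation, and the bromine-flanked oxygen is held next to C6 so that intramolecularity offsets its low nucleophilicity. Dilution, exclusion of light and oxygen and the absence of any metal should keep the three C–Br bonds and the new C–I bond untouched.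

Step 4
Reactants: 5 1,5-dibromo-2-(5-bromo-2-methoxyphenoxy)-3-iodobenzene
Product: 8 3,5-dibromo-2-(5-bromo-2-methoxyphenoxy)phenol, via arylmagnesium chloride 6 (not isolated), via dimethyl arylboronate 7 (not isolated)
Conditions: iPrMgCl·LiCl (1.1 equiv), THF, −40 °C; B(OMe)3 (2 equiv), −40 °C → rt; 30% H2O2, aq NaOH, 0 °C → rt; aq Na2S2O3, then aq NH4Cl
Reagents that add atoms: hydrogen peroxide, OO (oxygen of the new hydroxyl of 8); isopropylmagnesium chloride–lithium chloride, CC(C)[Mg]Cl.[Li]Cl (MgCl of 6 only); trimethyl borate, COB(OC)OC (B(OMe)2 group of 7 only)
Why: Halogen–magnesium exchange with iPrMgCl·LiCl is far faster at C–I than at C–Br and is further accelerated by the ortho aryloxy group, so at −40 °C the three bromides should remain; 6 has no ortho halogen and cannot form an aryne by loss of a magnesium halide. Borylation with B(OMe)3 and peroxide oxidation with 1,2-shift of the aryl group from boron to oxygen is the standard phenol synthesis from aryl organometallics.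

## Compound list

1 | 4-bromo-2-iodoanisole (4-bromo-2-iodo-1-methoxybenzene) | COc1ccc(Br)cc1I | starting material
2 | 4-bromo-2-(diacetoxyiodo)anisole | COc1ccc(Br)cc1I(OC(C)=O)OC(C)=O | intermediate
3 | 2,4-dibromophenol | Oc1ccc(Br)cc1Br | starting material
4 | 2,4-dibromo-6-[(5-bromo-2-methoxyphenyl)iodonio]phenolate | [O-]c1c(Br)cc(Br)cc1[I+]c1cc(Br)ccc1OC | intermediate
5 | 1,5-dibromo-2-(5-bromo-2-methoxyphenoxy)-3-iodobenzene | COc1ccc(Br)cc1Oc1c(I)cc(Br)cc1Br | intermediate
6 | [3,5-dibromo-2-(5-bromo-2-methoxyphenoxy)phenyl]magnesium chloride, LiCl complex (formed in the flask in step 4) | COc1ccc(Br)cc1Oc1c([Mg]Cl)cc(Br)cc1Br | intermediate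
7 | dimethyl [3,5-dibromo-2-(5-bromo-2-methoxyphenoxy)phenyl]boronate (formed in the flask in step 4) | COc1ccc(Br)cc1Oc1c(B(OC)OC)cc(Br)cc1Br | intermediate
8 | 3,5-dibromo-2-(5-bromo-2-methoxyphenoxy)phenol | COc1ccc(Br)cc1Oc1c(O)cc(Br)cc1Br | target

## Step count and least certain steps

Total step count: 4. Longest linear sequence: 4 steps (1 → 2 → 4 → 5 → 8); 3 enters in step 2.

**Step 3 (key step).**
- Most likely failure: the aryl shift is outrun by fragmentation of the zwitterion, that is, cleavage of the bond between iodine and ring B with loss of aryl iodide 1 and oligomerisation of the remaining phenol fragment. The migrating ring is electron-rich and the attacking oxygen is flanked by bromine.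
- Fallback (sets out from 3, comes back at 5): 3 would be iodinated at its free ortho carbon with N-iodosuccinimide and catalytic TsOH in MeCN to 2,4-dibromo-6-iodophenol F1. F1 would then be O-arylated with commercial (5-bromo-2-methoxyphenyl)boronic acid in a Chan–Lam coupling (catalytic Cu(OAc)2, pyridine, 4 Å molecular sieves, CH2Cl2, O2 atmosphere, room temperature), which should give 5 directly. This oxidative coupling at divalent copper runs at room temperature, should not insert into C–Br or C–I bonds and is a known way to arylate 2,6-dihalophenols.

**Step 2.**
- Most likely failure: two-electron oxidation of the phenoxide (attack at the bromine-bearing para carbon with capture by methanol) or simple reduction of 2 competes with C–I bond formation at the ortho carbon. The zwitterion may also decompose before it precipitates.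
- Fallback (sets out from 3, comes back at 4): the roles of the rings are exchanged, so that trivalent iodine is generated on ring B and ring A is attached as the nucleophile. 3 would be iodinated and acetylated in one flask (N-iodosuccinimide, cat. TsOH, MeCN; then Ac2O, pyridine; the free iodophenol is F1 of the preceding fallback) to 2,4-dibromo-6-iodophenyl acetate F2. Oxidation of F2 with mCPBA and TsOH·H2O in CH2Cl2/CF3CH2OH in the presence of 4-bromoanisole should give (2-acetoxy-3,5-dibromophenyl)(5-bromo-2-methoxyphenyl)iodonium 4-methylbenzenesulfonate F3 by electrophilic substitution ortho to the methoxy group, the para position being blocked by bromine. Cold methanolic KOH would then cleave the aryl acetate of F3 and deliver 4.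

**Step 4.**
- Most likely failure: incomplete chemoselectivity of the halogen–magnesium exchange (exchange at the bromine ortho to the ether oxygen) or protonation of 6 before borate formation, which would give the deiodinated ether.
- Fallback (sets out from 5, comes back at 8): a Miyaura borylation at the C–I bond (B2pin2, KOAc, PdCl2(dppf), dioxane, 80 °C), in which zerovalent palladium inserts into C–I much faster than into C–Br, would give 2-[3,5-dibromo-2-(5-bromo-2-methoxyphenoxy)phenyl]-4,4,5,5-tetramethyl-1,3,2-dioxaborolane F4 (the same boronate as A9 of alternative 2). F4 can be purified before oxidation with H2O2 and aqueous NaOH to 8.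

## Further compounds

F1 | step 3 | 2,4-dibromo-6-iodophenol | Oc1c(Br)cc(Br)cc1I
F2 | step 2 | 2,4-dibromo-6-iodophenyl acetate | CC(=O)Oc1c(Br)cc(Br)cc1I
F3 | step 2 | (2-acetoxy-3,5-dibromophenyl)(5-bromo-2-methoxyphenyl)iodonium 4-methylbenzenesulfonate | CC(=O)Oc1c(Br)cc(Br)cc1[I+]c1cc(Br)ccc1OC.Cc1ccc(cc1)S(=O)(=O)[O-]
F4 | step 4 | 2-[3,5-dibromo-2-(5-bromo-2-methoxyphenoxy)phenyl]-4,4,5,5-tetramethyl-1,3,2-dioxaborolane | COc1ccc(Br)cc1Oc1c(B2OC(C)(C)C(C)(C)O2)cc(Br)cc1Br
A1 | alternative 1 | 2-(benzyloxy)-4,6-dibromophenol | Oc1c(Br)cc(Br)cc1OCc1ccccc1
A2 | alternative 1 | 1-[2-(benzyloxy)-4,6-dibromophenoxy]propan-2-one | CC(=O)COc1c(Br)cc(Br)cc1OCc1ccccc1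
A3 | alternative 1 | 2-bromo-1,3-bis(dimethylamino)trimethinium hexafluorophosphate | CN(C)C=C(Br)C=[N+](C)C.F[P-](F)(F)(F)(F)F
A4 | alternative 1 | 2-[2-(benzyloxy)-4,6-dibromophenoxy]-4-bromophenol | Oc1ccc(Br)cc1Oc1c(Br)cc(Br)cc1OCc1ccccc1
A5 | alternative 1 | 1-(benzyloxy)-3,5-dibromo-2-(5-bromo-2-methoxyphenoxy)benzene | COc1ccc(Br)cc1Oc1c(Br)cc(Br)cc1OCc1ccccc1
A6 | alternative 2 | 3,5-dibromo-2H-pyran-2-one | O=C1OC=C(Br)C=C1Br
A7 | alternative 2 | 2-[(2-methoxyphenoxy)ethynyl]-4,4,5,5-tetramethyl-1,3,2-dioxaborolane | COc1ccccc1OC#CB1OC(C)(C)C(C)(C)O1
A8 | alternative 2 | 2-[3,5-dibromo-2-(2-methoxyphenoxy)phenyl]-4,4,5,5-tetramethyl-1,3,2-dioxaborolane | COc1ccccc1Oc1c(B2OC(C)(C)C(C)(C)O2)cc(Br)cc1Br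
A9 | alternative 2 | 2-[3,5-dibromo-2-(5-bromo-2-methoxyphenoxy)phenyl]-4,4,5,5-tetramethyl-1,3,2-dioxaborolane | COc1ccc(Br)cc1Oc1c(B2OC(C)(C)C(C)(C)O2)cc(Br)cc1Br
A10 | alternative 3 | 2-[2-(benzyloxy)-4,6-dibromophenoxy]cyclohex-2-en-1-one | O=C1CCCC=C1Oc1c(Br)cc(Br)cc1OCc1ccccc1
A11 | alternative 3 | 1-(benzyloxy)-3,5-dibromo-2-(2-methoxyphenoxy)benzene | COc1ccccc1Oc1c(Br)cc(Br)cc1OCc1ccccc1
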